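**Plan**

1. Ring C is cut at O1–C2 and C2–C3 (C2 is a one-carbon unit from an amide acetal) and at C3–C4 (benzyl Grignard reagent on a Weinreb amide). This leaves ring A as a β-resorcylate ester whose ester carbon is C4.
2. Ring A is cut at C4a–C5. The enabling feature is that the oxygens on C7 and C8a (O1) are meta on ring A with the prenylated C8 between them. C4–C4a–C8a–C8–C7 is therefore a 1,3,5-tricarbonyl chain with C8 as its central carbon, and the unsubstituted C5 is an aldehyde-level carbon, carried as the enol ether end of a methoxyenone (C7 carbonyl, C6=C5–OMe).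
3. The open chain is cut at C7–C8 (acylation of a keto ester dianion) and at C8–CH2 of the prenyl group (alkylation of the methyl acetoacetate dianion), so the prenyl group is in place before ring A exists.
4. Forward: two dianion steps join the chain and methoxide folds it into ring A. Then follow 7-O-methylation, MOM protection of the future O1, Weinreb amide formation, benzylation, deprotection, and closure of ring C last.
5. Stereochemistry: the target has no stereocentre. The only defined geometry on the way is the E enol ether of the purchased acrylate, which is consumed in the ring closure.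

Key step: step 4

Remark: the open-chain precursor is racemic at its single methine and largely enolised; enolates, fleeting ring intermediates and the enaminone that are not isolated are drawn without descriptors where their configuration is mixed.

**Route**

Step 1
Reactants: 1 methyl acetoacetate; 2 prenyl bromide (1-bromo-3-methylbut-2-ene)
Product: 4 methyl 7-methyl-3-oxooct-6-enoate, via acetoacetate dianion 3 (not isolated)
Conditions: NaH (1.1 equiv), THF, 0 °C; n-BuLi (1.05 equiv), 0 °C; 2 (1.0 equiv), 0 °C → rt; dilute HCl
Reagents that add atoms: none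
Why: Acetoacetate dianion γ-alkylation, in which the terminal carbanion is far more nucleophilic than the stabilised β-keto ester enolate and displaces bromide at the primary allylic carbon (SN2).

Step 2
Reactants: 5 methyl (E)-3-methoxyacrylate
Product: 6 (E)-N,3-dimethoxy-N-methylprop-2-enamide
Conditions: MeNHOMe·HCl (1.5 equiv), i-PrMgCl (3.0 equiv), THF, −20 °C → 0 °C; aq NH4Cl
Reagents that add atoms: N,O-dimethylhydroxylamine hydrochloride, CNOC.Cl
Why: Weinreb aminolysis of an ester by the chloromagnesium amide, where the β-methoxy group makes the acrylate a vinylogous carbonate and a poor Michael acceptor, so the hard amide should attack the ester carbonyl and leave the E enol ether intact.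

Step 3
Reactants: 4 methyl 7-methyl-3-oxooct-6-enoate; 6 (E)-N,3-dimethoxy-N-methylprop-2-enamide
Product: 8 methyl (E)-7-methoxy-4-(3-methylbut-2-enyl)-3,5-dioxohept-6-enoate, via keto ester dianion 7 (not isolated)
Conditions: 4 (1.5 equiv), NaH, THF, 0 °C; n-BuLi, −10 °C; 6 (1.0 equiv), −78 °C → 0 °C; cold dilute HCl to pH 5
Reagents that add atoms: none
Why: Weinreb ketone synthesis on a β-keto ester dianion, in which the γ-carbanion acylates at the amide carbonyl and the N-methoxy-N-methyl amide releases the acidic 1,3-diketone only at the quench, so it neither protonates unreacted dianion nor is attacked twice, while work-up at pH 5 spares the enol ether.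

Step 4
Reactants: 8 methyl (E)-7-methoxy-4-(3-methylbut-2-enyl)-3,5-dioxohept-6-enoate
Product: 11 methyl 2,4-dihydroxy-3-(3-methylbut-2-enyl)benzoate, via cyclised methoxy adduct 9 (not isolated), via cyclohexenedione tautomer 10 (not isolated)
Conditions: NaOMe (3 equiv), MeOH, 0 °C → 65 °C; then dilute HCl to pH 3, 0 °C
Reagents that add atoms: none
Why: In chain numbering, methoxide deprotonates the β-keto ester methylene C2 (future C4a), which adds to C7 (future C5), the β-carbon of the methoxyenone, to give 9; E1cB loss of methoxide across C2–C7 gives the enedione 10, whose two keto groups enolise to the aromatic ring of 11. The closest known reaction type is the polyketide-type intramolecular aldol condensation with aromatisation that folds 3,5,7-tricarbonyl esters into β-resorcylates, here with the aldehyde masked as a vinylogous ester that reacts by addition–elimination. Ring A closes in a 6-endo-trig mode, the C6=C7 bond lying inside the new ring, and C4a–C5 is the only skeletal bond made. No stereocentre survives, since the sp3 centres of 9 and the methine of 10 are erased on aromatisation. The selectivity needed is carbon over oxygen closure: the C4 carbanion could only close a four-membered ring, and both oxygen-closure products (the 4-pyranone from enol oxygen onto C7 and the 2-pyranone lactone from enol oxygen onto the ester) should be reopened by methoxide in methanol, whereas methoxide loss followed by aromatisation is irreversible and drains the material to 11. Methyl ester, methoxide base and methoxide leaving group are matched so no ester exchange can scramble the product, and the isolated trisubstituted alkene is inert to base.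

Step 5
Reactants: 11 methyl 2,4-dihydroxy-3-(3-methylbut-2-enyl)benzoate
Product: 12 methyl 2-hydroxy-4-methoxy-3-(3-methylbut-2-enyl)benzoate
Conditions: MeI (1.05 equiv), K2CO3 (1.1 equiv), acetone, rt
Reagents that add atoms: iodomethane, CI
Why: Williamson O-methylation, selective because the 4-hydroxyl para to the ester is the more acidic and is free, whereas the 2-hydroxyl is locked in a hydrogen bond to the ester carbonyl.

Step 6
Reactants: 12 methyl 2-hydroxy-4-methoxy-3-(3-methylbut-2-enyl)benzoate
Product: 13 methyl 4-methoxy-2-(methoxymethoxy)-3-(3-methylbut-2-enyl)benzoate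
Conditions: NaH (1.3 equiv), DMF, 0 °C; MOMCl (1.3 equiv), 0 °C → rt
Reagents that add atoms: chloromethyl methyl ether, COCCl
Why: Williamson-type acetal protection, in which NaH breaks the hydrogen bond by forming the phenoxide and the reactive chloromethyl ether alkylates it on oxygen, removing the acidic proton ahead of the two organomagnesium steps.

Step 7
Reactants: 13 methyl 4-methoxy-2-(methoxymethoxy)-3-(3-methylbut-2-enyl)benzoate
Product: 14 N,4-dimethoxy-2-(methoxymethoxy)-N-methyl-3-(3-methylbut-2-enyl)benzamide
Conditions: MeNHOMe·HCl (2 equiv), i-PrMgCl (4 equiv), THF, −20 °C → rt; aq NH4Cl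
Reagents that add atoms: N,O-dimethylhydroxylamine hydrochloride, CNOC.Cl
Why: Weinreb aminolysis of the aryl ester by the chloromagnesium amide, to which the MOM acetal, the aryl methyl ether and the prenyl alkene are inert.

Step 8
Reactants: 15 2,4,5-trimethoxybenzyl alcohol
Product: 16 1-(chloromethyl)-2,4,5-trimethoxybenzene
Conditions: SOCl2 (1.2 equiv), CH2Cl2, 0 °C; evaporate, use at once
Reagents that add atoms: thionyl chloride, O=S(Cl)Cl
Why: Chlorodehydroxylation through the chlorosulfite, fast at 0 °C for an electron-rich benzylic alcohol (a catalogue chemical, otherwise one NaBH4 reduction from the commercial aldehyde), with the chloride used immediately because it self-alkylates on storage.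

Step 9
Reactants: 14 N,4-dimethoxy-2-(methoxymethoxy)-N-methyl-3-(3-methylbut-2-enyl)benzamide; 16 1-(chloromethyl)-2,4,5-trimethoxybenzene
Product: 18 1-[4-methoxy-2-(methoxymethoxy)-3-(3-methylbut-2-enyl)phenyl]-2-(2,4,5-trimethoxyphenyl)ethan-1-one, via benzylic Grignard reagent 17 (not isolated)
Conditions: 16 (2 equiv), Mg turnings (excess), THF, 0 °C, slow addition; then 14, 0 °C → rt; aq NH4Cl
Reagents that add atoms: none
Why: Weinreb ketone synthesis, in which the benzylic Grignard reagent, formed cold and dilute over excess magnesium to hold back Wurtz coupling, adds once to the N-methoxy-N-methyl amide and the ketone is released only on work-up.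

Step 10
Reactants: 18 1-[4-methoxy-2-(methoxymethoxy)-3-(3-methylbut-2-enyl)phenyl]-2-(2,4,5-trimethoxyphenyl)ethan-1-one
Product: 19 1-[2-hydroxy-4-methoxy-3-(3-methylbut-2-enyl)phenyl]-2-(2,4,5-trimethoxyphenyl)ethan-1-one
Conditions: HCl (1.25 M in MeOH), 0 °C → rt
Reagents that add atoms: none
Why: Acid-catalysed acetal exchange with methanol removes the MOM group, helped by the neighbouring carbonyl, and dilute acid at room temperature should leave the prenyl alkene and the four aryl methyl ethers untouched.

Step 11
Reactants: 19 1-[2-hydroxy-4-methoxy-3-(3-methylbut-2-enyl)phenyl]-2-(2,4,5-trimethoxyphenyl)ethan-1-one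
Product: 21 prebarbigerone, 7-methoxy-8-(3-methylbut-2-enyl)-3-(2,4,5-trimethoxyphenyl)-4H-chromen-4-one, via enaminone 20 (not isolated)
Conditions: Me2NCH(OMe)2 (3 equiv), toluene, 95 °C
Reagents that add atoms: N,N-dimethylformamide dimethyl acetal, COC(OC)N(C)C
Why: Isoflavone synthesis from a 2-hydroxydeoxybenzoin, in which the acidic benzylic methylene condenses with the amide acetal to the enaminone 20 and the phenol then adds to its β-carbon (6-endo-trig addition–elimination) with loss of dimethylamine to close ring C.

**Compound list**

1 | methyl acetoacetate | CC(=O)CC(=O)OC | starting material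
2 | prenyl bromide (1-bromo-3-methylbut-2-ene) | CC(C)=CCBr | starting material
3 | sodium lithium dianion of methyl acetoacetate (dienolate) | C=C([O-])C=C([O-])OC.[Na+].[Li+] | intermediate
4 | methyl 7-methyl-3-oxooct-6-enoate | CC(C)=CCCC(=O)CC(=O)OC | intermediate
5 | methyl (E)-3-methoxyacrylate | CO/C=C/C(=O)OC | starting material
6 | (E)-N,3-dimethoxy-N-methylprop-2-enamide | CO/C=C/C(=O)N(C)OC | intermediate
7 | sodium lithium dianion of methyl 7-methyl-3-oxooct-6-enoate (dienolate, geometry not defined) | CC(C)=CCC=C([O-])C=C([O-])OC.[Na+].[Li+] | intermediate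
8 | methyl (E)-7-methoxy-4-(3-methylbut-2-enyl)-3,5-dioxohept-6-enoate (racemic at C4, largely enolised) | CO/C=C/C(=O)C(CC=C(C)C)C(=O)CC(=O)OC | intermediate
9 | methyl 2-methoxy-5-(3-methylbut-2-enyl)-4,6-dioxocyclohexane-1-carboxylate (diastereomer mixture, fleeting) | COC(=O)C1C(OC)CC(=O)C(CC=C(C)C)C1=O | intermediate
10 | methyl 5-(3-methylbut-2-enyl)-4,6-dioxocyclohex-1-ene-1-carboxylate (racemic keto tautomer of 11) | COC(=O)C1=CCC(=O)C(CC=C(C)C)C1=O | intermediate
11 | methyl 2,4-dihydroxy-3-(3-methylbut-2-enyl)benzoate | COC(=O)c1ccc(O)c(CC=C(C)C)c1O | intermediate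
12 | methyl 2-hydroxy-4-methoxy-3-(3-methylbut-2-enyl)benzoate | COC(=O)c1ccc(OC)c(CC=C(C)C)c1O | intermediate
13 | methyl 4-methoxy-2-(methoxymethoxy)-3-(3-methylbut-2-enyl)benzoate | COCOc1c(CC=C(C)C)c(OC)ccc1C(=O)OC | intermediate
14 | N,4-dimethoxy-2-(methoxymethoxy)-N-methyl-3-(3-methylbut-2-enyl)benzamide | COCOc1c(CC=C(C)C)c(OC)ccc1C(=O)N(C)OC | intermediate
15 | 2,4,5-trimethoxybenzyl alcohol | COc1cc(OC)c(CO)cc1OC | starting material
16 | 1-(chloromethyl)-2,4,5-trimethoxybenzene | COc1cc(OC)c(CCl)cc1OC | intermediate
17 | 2,4,5-trimethoxybenzylmagnesium chloride | COc1cc(OC)c(C[Mg]Cl)cc1OC | intermediate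
18 | 1-[4-methoxy-2-(methoxymethoxy)-3-(3-methylbut-2-enyl)phenyl]-2-(2,4,5-trimethoxyphenyl)ethan-1-one | COCOc1c(CC=C(C)C)c(OC)ccc1C(=O)Cc1cc(OC)c(OC)cc1OC | intermediate
19 | 1-[2-hydroxy-4-methoxy-3-(3-methylbut-2-enyl)phenyl]-2-(2,4,5-trimethoxyphenyl)ethan-1-one | COc1ccc(C(=O)Cc2cc(OC)c(OC)cc2OC)c(O)c1CC=C(C)C | intermediate
20 | 3-(dimethylamino)-1-[2-hydroxy-4-methoxy-3-(3-methylbut-2-enyl)phenyl]-2-(2,4,5-trimethoxyphenyl)prop-2-en-1-one (E/Z not defined) | COc1ccc(C(=O)C(=CN(C)C)c2cc(OC)c(OC)cc2OC)c(O)c1CC=C(C)C | intermediate
21 | prebarbigerone, 7-methoxy-8-(3-methylbut-2-enyl)-3-(2,4,5-trimethoxyphenyl)-4H-chromen-4-one | COc1cc(OC)c(-c2coc3c(CC=C(C)C)c(OC)ccc3c2=O)cc1OC | target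

**Count and risks**

Total steps: 11. Longest linear sequence: 9 steps (steps 1, 3, 4, 5, 6, 7, 9, 10, 11, from methyl acetoacetate).

Steps most likely to fail:

Step 3. The secondary carbanion of 7 may attack the β-carbon of 6 and expel methoxide (vinylogous substitution), or merely be protonated, instead of adding to the amide carbonyl. The fallback sets out from 4 and returns at 8, and changes the acyl donor to a saturated, acetal-masked one that offers no conjugate position. Methyl 3,3-dimethoxypropanoate is converted with MeNHOMe·HCl and i-PrMgCl, as in step 2, into N,3,3-trimethoxy-N-methylpropanamide F1. The dianion 7, made from 4 as before, is acylated by F1 to give methyl 7,7-dimethoxy-4-(3-methylbut-2-enyl)-3,5-dioxoheptanoate F2. On exposure to NaOMe in MeOH, F2 should lose methanol by E1cB elimination to 8, which is thus formed in the flask of step 4 and carried straight on.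

Step 4. Closure through oxygen to a pyranone, or retro-Claisen scission of the 2-alkyl-1,3-diketone by methoxide, may outpace the carbon–carbon closure. The fallback sets out from 8 and returns at 11; it takes the oxygen closure on purpose and makes the carbocycle by a ring transformation. Catalytic pyridinium p-toluenesulfonate in toluene at 60 °C should close 8 to methyl 2-[3-(3-methylbut-2-enyl)-4-oxo-4H-pyran-2-yl]acetate F3 with loss of methanol, which ties up the cleavable diketone as a vinylogous ester. Mg(OMe)2 in MeOH at reflux should then open the pyranone at C6 and close the magnesium-chelated chain through the same aldol bond, the known pyranone-to-resorcylate rearrangement, to give 11.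

Step 9. Wurtz homocoupling and self-alkylation of the electron-rich benzylic chloride during magnesium insertion may leave too little organometallic reagent. The fallback sets out from 14 and returns at 18, and brings ring B in as an aryl electrophile instead of a benzyl nucleophile. MeMgBr (THF, 0 °C) converts 14 into 1-[4-methoxy-2-(methoxymethoxy)-3-(3-methylbut-2-enyl)phenyl]ethan-1-one F4. Palladium-catalysed α-arylation of its enolate with 1-bromo-2,4,5-trimethoxybenzene (Pd2(dba)3, XPhos, NaOt-Bu, toluene, 80 °C) then gives 18. The trisubstituted prenyl alkene is a poor Heck acceptor and the MOM acetal is stable to the base.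

**Further compounds**

F1 | step 3 | N,3,3-trimethoxy-N-methylpropanamide | COC(OC)CC(=O)N(C)OC
F2 | step 3 | methyl 7,7-dimethoxy-4-(3-methylbut-2-enyl)-3,5-dioxoheptanoate | COC(OC)CC(=O)C(CC=C(C)C)C(=O)CC(=O)OC
F3 | step 4 | methyl 2-[3-(3-methylbut-2-enyl)-4-oxo-4H-pyran-2-yl]acetate | COC(=O)Cc1occc(=O)c1CC=C(C)C
F4 | step 9 | 1-[4-methoxy-2-(methoxymethoxy)-3-(3-methylbut-2-enyl)phenyl]ethan-1-one | COCOc1c(CC=C(C)C)c(OC)ccc1C(C)=O
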